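Take the flask as charged and say first where the Z goes: X.G is formed from the G that has been made.

Z 0.50 mM; Q 1.00 equiv; X 0.05 mol%

    Z + X → X + G (k1 = 1.74 × 10⁶ /M/s)
    X + G ⇌ X.G (K2 = 24200 /M, k2 = 1.65 × 10⁶ /M/s)
    Q + X.G → X + E (k3 = 8.17 × 10⁵ /M/s)
    2 Z → Z2 (k4 = 0.819 /M/s)
    Z + Q → Z.Q (k5 = 452 /M/s)

- a species is counted by the Z in it: one Z2 counts as two
- a step written with two of one species runs at k times the square of its concentration and takes two of it each time
- charge of Z (flask): 0.50 mM

- the form that holds most of the catalyst when 5.0% of the Z are converted (X.G / X)
- its share of the catalyst then
- apparent order in Q when 5.0% of the Z are converted (percent change of the rate of making E for one percent more Q charged)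
- factor on the rate of making E when 5.0% of the Z are converted if X is charged twice over

By what routes does Z leave at the start? X takes it with a first-order constant of 0.435 /s, and Q takes it with 0.226 /s. Their ratio, Z lost through X per Z lost through Q, is the split, here 1.92. So 65.8% of the Z lost by these two routes at the start becomes G.

How much G stands at 5.0% conversion? I take 0.0165 mM, reached after about 0.0756 s.

And the catalyst? X meets that G at 27.1 /s. X.G leaves forward at 410 /s and backward at 68.2 /s, together 477 /s.

Why may these two simply be divided? X.G lives 2.10 ms, which is far shorter than the time to that conversion, so it keeps pace with G. X.G per X is then 0.0569, a logarithm to base ten of −1.24. The resting state is X, with a share of 94.6%.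

Now the weak spot: one percent more Q? I sum three contributions to the order: plus 0.143 from the backward share of the exit, minus 0.342 from G lost to the Q route, and plus 0.0646 from free X. I commit to an order of −0.134.

With twice the X? The split is then twice as large, so G at that conversion rises by a factor 1.21, and the rate by 2.39.

The forecast, close to these but not the same, gives X at 94.7%, an order of −0.14 and a factor of 2.37, saying: “More Q speeds E only slightly because X.G mostly goes forward anyway”.

The simulation gives X at 94.8%, an order of −0.11 and a factor of 2.35.

In this flask Z was used through X 1.6 times as fast as through Q at 1.36 s, a ratio lower than the split of 1.92 at the start. In the second flask, with twice the X, the split gives a factor of 0.603 on the time to 5.0% conversion, and that run took 0.606 of the time.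

The numbers of this flask are assumed; no experiment stands behind them.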